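**Retrosynthetic overview**
1. Feature: the only ring to build is the tetrahydrofuran O1/C2–C5 (2S,3R,4R,5R). The C2 aryl, C3 methyl and C5 aryl share one face and only the C4 methyl lies on the other. This crowded 2,3-cis/2,5-cis array is kinetic and would be lost in any closure through a free benzylic cation.
2. Last cuts: the two ArO–C8 ether bonds. Both arms are threo but mirror images, (7R,8R) on the C2 aryl and (7S,8S) on the C5 aryl. The two phenols must therefore be distinguished (benzyl on the C2 aryl, allyl on the C5 aryl), and both lactate antipodes are needed.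
3. The C4 methyl is traced back through CH2OMs, CH2OH and CO2Me to a geminal diester at C4.
4. The ring is cut at O1–C2 and C4–C5 into a (2R,3S)-trans-2-aryl-3-methylcyclopropane-1,1-diester and O-allylvanillin. Rear-side attack at C2 turns trans (cyclopropane) into 2,3-cis (tetrahydrofuran).
5. Ring order: cyclopropane first, tetrahydrofuran second. The cyclopropane comes from E-O-benzylisoeugenol and the malonate iodonium ylide with [Cu(MeCN)4]PF6 and a bis(oxazoline). This system is preferred because Rh2(O2CR)4/diazomalonate systems are proven only on terminal styrenes.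

Key step: step 5

Remark on locants: O1, C2 (aryl from the cyclopropane), C3, C4 and C5 (aryl from the aldehyde) are kept for every tetrahydrofuran below. In the arms, C7 is the ketone or carbinol carbon and C8 is the O-bearing methine.
Assumption: the ligand antipode that leads to (2R,3S)-5 is chosen from the sense of induction on the parent E-β-methylstyrene; both antipodes are made in the same way from (R)- or (S)-phenylglycinol.

Step 1
Reactants: 1 (E)-isoeugenol
Product: 2 (E)-O-benzylisoeugenol (1-benzyloxy-2-methoxy-4-[(E)-prop-1-enyl]benzene)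
Conditions: BnBr, K2CO3, DMF, rt; recrystallise (EtOH)
Reagents that add atoms: benzyl bromide, BrCc1ccccc1
Why: Williamson etherification of the phenol; recrystallising the crystalline ether should remove any Z isomer, which matters because the alkene geometry becomes the trans relation of the cyclopropane.

Step 2
Reactants: 3 dimethyl malonate
Product: 4 phenyliodonium ylide of dimethyl malonate
Conditions: PhI(OAc)2, KOH, MeCN, 0 °C
Reagents that add atoms: (diacetoxyiodo)benzene, CC(=O)OI(OC(C)=O)c1ccccc1
Why: Known base-mediated condensation of an active methylene compound with PhI(OAc)2, giving a storable carbene source that avoids the diazo compound.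

Step 3
Reactants: 2 (E)-O-benzylisoeugenol; 4 phenyliodonium ylide of dimethyl malonate
Product: 5 dimethyl (2R,3S)-2-(4-benzyloxy-3-methoxyphenyl)-3-methylcyclopropane-1,1-dicarboxylate (aryl and methyl trans)
Conditions: [Cu(MeCN)4]PF6 (5 mol %), dibenzyl-bridged bis(4-phenyloxazoline) ligand (SaBOX type, 6 mol %), 4 Å MS, toluene, 0 °C to rt; recrystallise
Reagents that add atoms: none
Why: Copper-carbene [2+1] cyclopropanation, a catalyst type shown to give 1,1-cyclopropane diesters from E-1,2-disubstituted styrenes with high enantioselectivity; concerted syn addition carries the E geometry into the trans C2/C3 relation, the ligand pocket selects the alkene face, and recrystallisation should bring the diester to enantiopurity.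

Step 4
Reactants: 6 vanillin
Product: 7 O-allylvanillin (4-allyloxy-3-methoxybenzaldehyde)
Conditions: allyl bromide, K2CO3, DMF, rt
Reagents that add atoms: allyl bromide, C=CCBr
Why: Williamson etherification; the allyl ether is orthogonal to the benzyl ether and tolerates a catalytic Lewis acid.

Step 5
Reactants: 5 dimethyl (2R,3S)-2-(4-benzyloxy-3-methoxyphenyl)-3-methylcyclopropane-1,1-dicarboxylate; 7 O-allylvanillin
Product: 9 dimethyl (2S,3R,5S)-2-(4-benzyloxy-3-methoxyphenyl)-5-(4-allyloxy-3-methoxyphenyl)-3-methyltetrahydrofuran-4,4-dicarboxylate (2,3-cis and 2,5-cis), via oxocarbenium malonate zwitterion 8 (not isolated)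
Conditions: AlCl3 (10–20 mol %), 7 (2 equiv), 4 Å MS, CH2Cl2, −30 to 0 °C; Et3N quench at full conversion
Reagents that add atoms: none
Why: AlCl3 chelates the two ester carbonyls of 5 and stretches the bond between the aryl-bearing carbon (future C2) and the diester carbon (future C4) into a tight ion pair, the carbonyl oxygen of 7 attacks C2 from the side opposite the departing malonate (SN2-like) to give zwitterion 8, and its aluminium malonate enolate adds to the oxocarbenium carbon (future C5). The closest known reaction is the Lewis acid catalysed formal [3+2] annulation of donor–acceptor cyclopropanes with aldehydes, which has been run on 2-(dialkoxyphenyl)-3-substituted cyclopropane-1,1-diesters. The tetrahydrofuran, the only ring formed, closes by an aldol-type 5-(enolexo)-endo-trig attack of C4 on the E-oxocarbenium ion, a mode that is open to cationic C=O+ acceptors. C2 is set by inversion of the (2R) carbon of 5, so the trans cyclopropane becomes the 2,3-cis pair, while C3 is not touched and keeps the configuration installed in step 3. C5 is set in an envelope transition state that places both aryl groups pseudo-equatorial, which gives 2,5-cis. The step needs cleavage of the aryl-bearing and not the methyl-bearing cyclopropane bond, which the donor aryl group secures, and substitution faster than ionisation or reopening of the product, which the chelating geminal diester, the electron-rich and therefore strongly nucleophilic carbonyl oxygen of 7 (in excess), the low temperature and the early quench secure.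

Step 6
Reactants: 9 tetrahydrofuran-4,4-diester
Product: 11 methyl (2S,3R,4R,5R)-2-(4-benzyloxy-3-methoxyphenyl)-5-(4-allyloxy-3-methoxyphenyl)-3-methyltetrahydrofuran-4-carboxylate (ester trans to the C3 methyl and to the C5 aryl), via all-cis (4S)-ester 10 (not isolated)
Conditions: LiCl, H2O, DMSO, 150 °C; crude, then NaOMe (0.2 equiv), MeOH, 50 °C
Reagents that add atoms: none
Why: Krapcho demethoxycarbonylation (chloride SN2 at a methyl ester, loss of CO2, protonation of the ester enolate); protonation from the open face opposite the three cis substituents should first favour the all-cis ester 10, methoxide equilibration through the same enolate then moves the ester to the thermodynamic face trans to both neighbours (4R), ring opening by β-elimination is a disfavoured reverse 5-endo-trig process, and 150 °C lies well below the aromatic Claisen range of the allyl ether.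

Step 7
Reactants: 11 tetrahydrofuran-4-carboxylate
Product: 12 [(2S,3R,4S,5R)-2-(4-benzyloxy-3-methoxyphenyl)-5-(4-allyloxy-3-methoxyphenyl)-3-methyltetrahydrofuran-4-yl]methanol
Conditions: LiAlH4, THF, 0 °C
Reagents that add atoms: none
Why: Hydride reduction of the ester to the primary alcohol; no stereocentre is touched (the C4 descriptor changes by priority only) and the benzyl, allyl and methyl ethers are inert.

Step 8
Reactants: 12 C4 hydroxymethyl compound
Product: 13 methanesulfonate of 12, (2S,3R,4S,5R)
Conditions: MsCl, Et3N, CH2Cl2, 0 °C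
Reagents that add atoms: methanesulfonyl chloride, CS(=O)(=O)Cl
Why: O-sulfonylation of an unhindered primary alcohol, the only nucleophilic site in 12.

Step 9
Reactants: 13 mesylate
Product: 14 (2S,3R,4R,5R)-2-(4-benzyloxy-3-methoxyphenyl)-5-(4-allyloxy-3-methoxyphenyl)-3,4-dimethyltetrahydrofuran
Conditions: LiEt3BH, THF, 0 °C to rt
Reagents that add atoms: none
Why: SN2 displacement of a primary mesylate by the strongly nucleophilic triethylborohydride (sulfonate deoxygenation) turns CH2OMs into the C4 methyl without touching a stereocentre.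

Step 10
Reactants: 14 differentially protected core
Product: 15 (2S,3R,4R,5R)-2-(4-benzyloxy-3-methoxyphenyl)-5-(4-hydroxy-3-methoxyphenyl)-3,4-dimethyltetrahydrofuran
Conditions: Pd(PPh3)4 (5 mol %), morpholine, THF, rt
Reagents that add atoms: none
Why: Tsuji–Trost deallylation, in which zerovalent palladium ionises the allyl aryl ether to a π-allyl complex that morpholine traps; the benzyl ether is inert, and this phenol must be freed first because the later hydrogenolysis would saturate an allyl group.

Step 11
Reactants: 16 methyl (R)-lactate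
Product: 17 (R)-2-hydroxy-N-methoxy-N-methylpropanamide
Conditions: MeNHOMe·HCl, iPrMgCl, THF, −20 to 0 °C
Reagents that add atoms: N,O-dimethylhydroxylamine hydrochloride, CNOC.Cl
Why: Weinreb amide formation by aminolysis of the ester with the magnesium amide; the magnesium alkoxide of the free hydroxyl suppresses enolisation, so the stereocentre is retained.

Step 12
Reactants: 17 (R)-lactic Weinreb amide; 18 3,4-dimethoxyphenylmagnesium bromide (commercial THF solution)
Product: 19 (R)-1-(3,4-dimethoxyphenyl)-2-hydroxypropan-1-one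
Conditions: 18 (2.5 equiv), THF, 0 °C to rt; aq NH4Cl
Reagents that add atoms: none
Why: Weinreb ketone synthesis on the unprotected hydroxy amide; one equivalent of 18 deprotonates the hydroxyl, the next adds to give a chelated tetrahedral intermediate that collapses only on quench, so neither over-addition nor racemisation is expected.

Step 13
Reactants: 19 (R)-hydroxy ketone
Product: 20 (R)-1-(3,4-dimethoxyphenyl)-1-oxopropan-2-yl 4-methylbenzenesulfonate
Conditions: TsCl, pyridine, DMAP (cat.), CH2Cl2, 0 °C
Reagents that add atoms: p-toluenesulfonyl chloride, Cc1ccc(cc1)S(=O)(=O)Cl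
Why: O-sulfonylation leaves the C–O bond intact, so configuration is retained, and the weak base at 0 °C keeps enolisation low.

Step 14
Reactants: 15 C5-aryl phenol; 20 (R)-tosylate
Product: 21 core (2S,3R,4R,5R) whose C5 aryl carries at O-4 the (8S)-1-(3,4-dimethoxyphenyl)-1-oxopropan-2-yl group, with the C2 aryl still O-benzylated
Conditions: Cs2CO3 (1.1 equiv), MeCN, 0 °C to rt
Reagents that add atoms: none
Why: Williamson-type SN2 displacement of an α-keto tosylate by the caesium phenoxide with inversion, (R)-tosylate to (8S)-ether; the adjacent carbonyl accelerates substitution, and near-stoichiometric base at low temperature limits enolisation of the reagent and product.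

Step 15
Reactants: 21 aryloxy ketone
Product: 22 threo alcohol: core with the (7S,8S)-1-(3,4-dimethoxyphenyl)-1-hydroxypropan-2-yl arm on the C5 aryl and the C2 aryl O-benzylated
Conditions: polymer-bound borohydride (Amberlite IRA-400, BH4− form), MeOH/CH2Cl2, 0 °C to rt
Reagents that add atoms: none
Why: Polar Felkin–Anh controlled borohydride reduction; with a non-chelating ammonium counter-ion the aryloxy group stands anti to the incoming hydride, which passes over the C8 hydrogen, so the (8S) centre sets (7S) and the arm is threo.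

Step 16
Reactants: 22 benzyl ether with the first arm
Product: 23 the corresponding C2-aryl phenol (4-hydroxy-3-methoxyphenyl at C2) with the (7S,8S) arm on the C5 aryl
Conditions: H2 (1 atm), Pd/C, EtOAc, rt
Reagents that add atoms: none
Why: Catalytic hydrogenolysis of a phenolic benzyl ether, which under neutral conditions at one atmosphere is much faster than cleavage of the ring benzylic C–O bonds or of the benzylic alcohol.

Step 17
Reactants: 24 ethyl (S)-lactate
Product: 25 (S)-2-hydroxy-N-methoxy-N-methylpropanamide
Conditions: MeNHOMe·HCl, iPrMgCl, THF, −20 to 0 °C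
Reagents that add atoms: N,O-dimethylhydroxylamine hydrochloride, CNOC.Cl
Why: Weinreb amide formation as in step 11, in the antipodal series, with retention of the stereocentre.

Step 18
Reactants: 25 (S)-lactic Weinreb amide; 18 3,4-dimethoxyphenylmagnesium bromide
Product: 26 (S)-1-(3,4-dimethoxyphenyl)-2-hydroxypropan-1-one
Conditions: 18 (2.5 equiv), THF, 0 °C to rt; aq NH4Cl
Reagents that add atoms: none
Why: Weinreb ketone synthesis as in step 12, the chelated tetrahedral intermediate preventing over-addition and racemisation.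

Step 19
Reactants: 26 (S)-hydroxy ketone
Product: 27 (S)-1-(3,4-dimethoxyphenyl)-1-oxopropan-2-yl 4-methylbenzenesulfonate
Conditions: TsCl, pyridine, DMAP (cat.), CH2Cl2, 0 °C
Reagents that add atoms: p-toluenesulfonyl chloride, Cc1ccc(cc1)S(=O)(=O)Cl
Why: O-sulfonylation with retention, as in step 13.

Step 20
Reactants: 23 C2-aryl phenol; 27 (S)-tosylate
Product: 28 keto alcohol: core with the (7S,8S) hydroxy arm on the C5 aryl and the (8R)-1-(3,4-dimethoxyphenyl)-1-oxopropan-2-yl group on O-4 of the C2 aryl
Conditions: Cs2CO3 (1.1 equiv), MeCN, 0 °C to rt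
Reagents that add atoms: none
Why: SN2 etherification with inversion as in step 14, (S)-tosylate to (8R)-ether; only the phenol is deprotonated by carbonate, so the secondary benzylic alcohol of the first arm stays unalkylated.

Step 21
Reactants: 28 keto alcohol
Product: 29 target, (1R,2R)-1-(3,4-dimethoxyphenyl)-2-[4-[(2S,3R,4R,5R)-5-[4-[(1S,2S)-1-(3,4-dimethoxyphenyl)-1-hydroxypropan-2-yl]oxy-3-methoxyphenyl]-3,4-dimethyloxolan-2-yl]-2-methoxyphenoxy]propan-1-ol
Conditions: polymer-bound borohydride (Amberlite IRA-400, BH4− form), MeOH/CH2Cl2, 0 °C to rt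
Reagents that add atoms: none
Why: Polar Felkin–Anh reduction as in step 15, now under control of the (8R) centre, which sets (7R) and gives the second threo arm as the mirror image of the first.

**Compound list**
1 | (E)-isoeugenol | C/C=C/c1ccc(O)c(OC)c1 | starting material
2 | (E)-O-benzylisoeugenol | C/C=C/c1ccc(OCc2ccccc2)c(OC)c1 | intermediate
3 | dimethyl malonate | COC(=O)CC(=O)OC | starting material
4 | phenyliodonium ylide of dimethyl malonate | COC(=O)[C-](C(=O)OC)[I+]c1ccccc1 | intermediate
5 | dimethyl (2R,3S)-2-(4-benzyloxy-3-methoxyphenyl)-3-methylcyclopropane-1,1-dicarboxylate | COc1cc([C@H]2[C@H](C)C2(C(=O)OC)C(=O)OC)ccc1OCc1ccccc1 | intermediate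
6 | vanillin | O=Cc1ccc(O)c(OC)c1 | starting material
7 | O-allylvanillin | C=CCOc1ccc(C=O)cc1OC | intermediate
8 | ring-opened E-oxocarbenium malonate zwitterion (drawn without aluminium) | COc1cc([C@@H](/[O+]=C/c2ccc(OCC=C)c(OC)c2)[C@H](C)[C-](C(=O)OC)C(=O)OC)ccc1OCc1ccccc1 | intermediate
9 | dimethyl (2S,3R,5S)-2-(4-benzyloxy-3-methoxyphenyl)-5-(4-allyloxy-3-methoxyphenyl)-3-methyltetrahydrofuran-4,4-dicarboxylate | COc1cc([C@H]2O[C@@H](c3ccc(OCC=C)c(OC)c3)C(C(=O)OC)(C(=O)OC)[C@H]2C)ccc1OCc1ccccc1 | intermediate
10 | methyl (2S,3R,4S,5R)-tetrahydrofuran-4-carboxylate, all-cis C4 epimer of 11 | COc1cc([C@H]2O[C@@H](c3ccc(OCC=C)c(OC)c3)[C@@H](C(=O)OC)[C@H]2C)ccc1OCc1ccccc1 | intermediate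
11 | methyl (2S,3R,4R,5R)-2-(4-benzyloxy-3-methoxyphenyl)-5-(4-allyloxy-3-methoxyphenyl)-3-methyltetrahydrofuran-4-carboxylate | COc1cc([C@H]2O[C@@H](c3ccc(OCC=C)c(OC)c3)[C@H](C(=O)OC)[C@H]2C)ccc1OCc1ccccc1 | intermediate
12 | (2S,3R,4S,5R) C4 hydroxymethyl compound | COc1cc([C@H]2O[C@@H](c3ccc(OCC=C)c(OC)c3)[C@H](CO)[C@H]2C)ccc1OCc1ccccc1 | intermediate
13 | (2S,3R,4S,5R) C4 mesyloxymethyl compound | COc1cc([C@H]2O[C@@H](c3ccc(OCC=C)c(OC)c3)[C@H](COS(C)(=O)=O)[C@H]2C)ccc1OCc1ccccc1 | intermediate
14 | (2S,3R,4R,5R)-2-(4-benzyloxy-3-methoxyphenyl)-5-(4-allyloxy-3-methoxyphenyl)-3,4-dimethyltetrahydrofuran | COc1cc([C@H]2O[C@@H](c3ccc(OCC=C)c(OC)c3)[C@H](C)[C@H]2C)ccc1OCc1ccccc1 | intermediate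
15 | (2S,3R,4R,5R)-2-(4-benzyloxy-3-methoxyphenyl)-5-(4-hydroxy-3-methoxyphenyl)-3,4-dimethyltetrahydrofuran | COc1cc([C@H]2O[C@@H](c3ccc(O)c(OC)c3)[C@H](C)[C@H]2C)ccc1OCc1ccccc1 | intermediate
16 | methyl (R)-lactate | C[C@@H](O)C(=O)OC | starting material
17 | (R)-2-hydroxy-N-methoxy-N-methylpropanamide | C[C@@H](O)C(=O)N(C)OC | intermediate
18 | 3,4-dimethoxyphenylmagnesium bromide | COc1ccc([Mg]Br)cc1OC | starting material
19 | (R)-1-(3,4-dimethoxyphenyl)-2-hydroxypropan-1-one | C[C@@H](O)C(=O)c1ccc(OC)c(OC)c1 | intermediate
20 | (R)-1-(3,4-dimethoxyphenyl)-1-oxopropan-2-yl tosylate | C[C@@H](OS(=O)(=O)c1ccc(C)cc1)C(=O)c1ccc(OC)c(OC)c1 | intermediate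
21 | core with the (8S) keto arm on the C5 aryl, C2 aryl O-benzyl | COc1cc([C@H]2O[C@@H](c3ccc(O[C@@H](C)C(=O)c4ccc(OC)c(OC)c4)c(OC)c3)[C@H](C)[C@H]2C)ccc1OCc1ccccc1 | intermediate
22 | core with the (7S,8S) hydroxy arm on the C5 aryl, C2 aryl O-benzyl | COc1cc([C@H]2O[C@@H](c3ccc(O[C@@H](C)[C@@H](O)c4ccc(OC)c(OC)c4)c(OC)c3)[C@H](C)[C@H]2C)ccc1OCc1ccccc1 | intermediate
23 | core with the (7S,8S) hydroxy arm on the C5 aryl, C2 aryl free phenol | COc1cc([C@H]2O[C@@H](c3ccc(O[C@@H](C)[C@@H](O)c4ccc(OC)c(OC)c4)c(OC)c3)[C@H](C)[C@H]2C)ccc1O | intermediate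
24 | ethyl (S)-lactate | C[C@H](O)C(=O)OCC | starting material
25 | (S)-2-hydroxy-N-methoxy-N-methylpropanamide | C[C@H](O)C(=O)N(C)OC | intermediate
26 | (S)-1-(3,4-dimethoxyphenyl)-2-hydroxypropan-1-one | C[C@H](O)C(=O)c1ccc(OC)c(OC)c1 | intermediate
27 | (S)-1-(3,4-dimethoxyphenyl)-1-oxopropan-2-yl tosylate | C[C@H](OS(=O)(=O)c1ccc(C)cc1)C(=O)c1ccc(OC)c(OC)c1 | intermediate
28 | core with the (7S,8S) hydroxy arm on the C5 aryl and the (8R) keto arm on the C2 aryl | COc1cc([C@H]2O[C@@H](c3ccc(O[C@@H](C)[C@@H](O)c4ccc(OC)c(OC)c4)c(OC)c3)[C@H](C)[C@H]2C)ccc1O[C@H](C)C(=O)c1ccc(OC)c(OC)c1 | intermediate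
29 | CNP0116650.16 | COc1ccc([C@@H](O)[C@@H](C)Oc2ccc([C@H]3O[C@@H](c4ccc(O[C@@H](C)[C@@H](O)c5ccc(OC)c(OC)c5)c(OC)c4)[C@H](C)[C@H]3C)cc2OC)cc1OC | target

**Step count**
Total step count: 21.
Longest linear sequence: 13 steps (1, 3, 5, 6, 7, 8, 9, 10, 14, 15, 16, 20, 21).

**Steps most likely to fail**

Step 5. The polarised C2–C4 bond may ionise fully before the aldehyde attacks, because the 4-benzyloxy-3-methoxyphenyl group stabilises a benzylic cation strongly; this would erode the inversion at C2. Reopening of the product by the Lewis acid would erode the 2,5-cis relation. The fallback redesigns the donor rather than the conditions. It sets out from 1 and returns at 9.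
- 1 is acetylated (Ac2O, pyridine) to (E)-isoeugenyl acetate F1.
- Cyclopropanation with 4 as in step 3 gives dimethyl (2R,3S)-2-(4-acetoxy-3-methoxyphenyl)-3-methylcyclopropane-1,1-dicarboxylate F2, whose aryl group is no better a donor than phenyl.
- Annulation with 7 under Sn(OTf)2 (cat., CH2Cl2, rt) gives the acetoxyaryl tetrahydrofuran diester F3. Phenyl-type donors are known to react with inversion under these conditions.
- K2CO3/MeOH frees the phenolic tetrahydrofuran diester F4, and BnBr/K2CO3 gives 9.

Step 3. Carbene transfer to the internal alkene may be sluggish, or the facial selectivity too low for enrichment by crystallisation. The fallback replaces asymmetric carbene transfer by a Michael-initiated ring closure followed by resolution. It sets out from 6 and 3 and returns at 5.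
- 6 is benzylated (BnBr, K2CO3) to O-benzylvanillin F5.
- Knoevenagel condensation with 3 (piperidine, AcOH, toluene, water removal) gives dimethyl 2-(4-benzyloxy-3-methoxybenzylidene)malonate F6.
- Diphenylsulfonium ethylide (from ethyldiphenylsulfonium tetrafluoroborate and LDA, THF, −78 °C; Corey–Chaykovsky type) gives the racemic trans cyclopropane diester F7. Bond rotation in the betaine favours the trans isomer.
- F7 is resolved by preparative chromatography on a chiral stationary phase to give 5.

Step 6. At 150 °C the ester enolate may undergo β-elimination with ring opening, the allyl ether may begin to rearrange thermally, and the C4 equilibration may stay incomplete. The fallback separates ester cleavage from decarboxylation so that neither needs high temperature. It sets out from 9 and returns at 11.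
- 9 is saponified at the less hindered ester, the one trans to the C3 methyl and the C5 aryl (KOH, MeOH/H2O, 40 °C), to the (4S) malonic half-acid F8.
- F8 is decarboxylated in DMSO at about 110 °C.
- The crude ester is equilibrated with NaOMe/MeOH as in step 6 to give 11.

**Further compounds**
F1 | step 5 | (E)-isoeugenyl acetate | C/C=C/c1ccc(OC(C)=O)c(OC)c1
F2 | step 5 | dimethyl (2R,3S)-2-(4-acetoxy-3-methoxyphenyl)-3-methylcyclopropane-1,1-dicarboxylate | COc1cc([C@H]2[C@H](C)C2(C(=O)OC)C(=O)OC)ccc1OC(C)=O
F3 | step 5 | dimethyl (2S,3R,5S)-2-(4-acetoxy-3-methoxyphenyl)-5-(4-allyloxy-3-methoxyphenyl)-3-methyltetrahydrofuran-4,4-dicarboxylate | COc1cc([C@H]2O[C@@H](c3ccc(OCC=C)c(OC)c3)C(C(=O)OC)(C(=O)OC)[C@H]2C)ccc1OC(C)=O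
F4 | step 5 | dimethyl (2S,3R,5S)-2-(4-hydroxy-3-methoxyphenyl)-5-(4-allyloxy-3-methoxyphenyl)-3-methyltetrahydrofuran-4,4-dicarboxylate | COc1cc([C@H]2O[C@@H](c3ccc(OCC=C)c(OC)c3)C(C(=O)OC)(C(=O)OC)[C@H]2C)ccc1O
F5 | step 3 | O-benzylvanillin | O=Cc1ccc(OCc2ccccc2)c(OC)c1
F6 | step 3 | dimethyl 2-(4-benzyloxy-3-methoxybenzylidene)malonate | COC(=O)C(=Cc1ccc(OCc2ccccc2)c(OC)c1)C(=O)OC
F7 | step 3 | racemic trans-dimethyl 2-(4-benzyloxy-3-methoxyphenyl)-3-methylcyclopropane-1,1-dicarboxylate (both enantiomers drawn) | COc1cc([C@H]2[C@H](C)C2(C(=O)OC)C(=O)OC)ccc1OCc1ccccc1.COc1cc([C@@H]2[C@@H](C)C2(C(=O)OC)C(=O)OC)ccc1OCc1ccccc1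
F8 | step 6 | (2S,3R,4S,5S)-2-(4-benzyloxy-3-methoxyphenyl)-5-(4-allyloxy-3-methoxyphenyl)-4-methoxycarbonyl-3-methyltetrahydrofuran-4-carboxylic acid | COc1cc([C@H]2O[C@@H](c3ccc(OCC=C)c(OC)c3)[C@](C(=O)OC)(C(=O)O)[C@H]2C)ccc1OCc1ccccc1
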